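**Plan**

1. Numbering (germacrane): C6 = lactone carbinol, C5 = ester carbinol, C4 = tertiary carbinol, C3–C1 = methylenes, C10 = CH(CH3), C9 = ketone, C8 = carbinol, C7 = ring-fusion CH, C11–C13 = lactone carbons. Retrosynthetic cuts in order: isovalerate C–O, C11=C13, lactone O6–C12, C4–OH (back to a (Z)-C3=C4 alkene), then C5–C6 by a retro-[3,3] shift that re-joins C3 to C8 (ten-membered ring back to a cyclohexanol), then C7–C11, C8–C7 and the C5–O bond.
2. Forward: the ring C8–C9–C10–C1–C2–C3 is bought as (S)-carvone (its isopropenyl group = C4, C5, C15). C5 is oxygenated and made an (E)-enol ether, C9 is masked as a ketal, and C8 is made a ketone that receives C7=C6 as an (E)-2-alkoxyvinyl group. An anionic oxy-Cope ring enlargement (6 to 10) then forms C5–C6, and the enolate takes up C11–C12. Lactone, methylene and ester come last.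
3. Stereochemistry: C10 comes from carvone. C3 of carvone steers the chair transition state and is traded for C5 and C6. C7 is set by outer-face alkylation of the ring enolate, C8 by chelate-controlled reduction, C4 by hydroxyl-directed epoxidation and hydride opening.
4. Enabling feature: C5 and C6 are the 1,6-ends of a hexa-1,5-diene C6=C7–C8–C3–C4=C5 hidden in the ten-membered ring. C8 bears oxygen (the oxy-Cope carbinol), C4 is a tertiary carbinol that a C3=C4 alkene can give, both ends bear oxygen (enol ethers), and C8–C9–C10–C1–C2–C3 with its methyl and its C3 branch is a p-menthane six-membered ring.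

Key step: step 11

Remark: the hydroxyl introduced in step 4 is oxidised away in step 7, so its configuration is immaterial; the isomer trans to the side chain is drawn. Minor epimers expected in steps 3, 4 and 9 would be removed by chromatography.

**Route**

Step 1
Reactants: 1 (S)-(+)-carvone
Product: 2 (5S)-5-(3-chloroprop-1-en-2-yl)-2-methylcyclohex-2-en-1-one
Conditions: Ca(OCl)2, CO2 (dry ice), CH2Cl2/H2O, 0 °C
Reagents that add atoms: calcium hypochlorite, [Ca+2].[O-]Cl.[O-]Cl
Why: hypochlorous acid released from Ca(OCl)2 by CO2 should chlorinate the electron-rich 1,1-disubstituted alkene in an ene-type allylic chlorination with double-bond shift, leaving the electron-poor enone alkene and the stereocentre untouched.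

Step 2
Reactants: 2 (5S)-5-(3-chloroprop-1-en-2-yl)-2-methylcyclohex-2-en-1-one; 3 4-methoxybenzyl alcohol
Product: 4 (5S)-5-{3-[(4-methoxybenzyl)oxy]prop-1-en-2-yl}-2-methylcyclohex-2-en-1-one
Conditions: 3, NaH, THF, 0 °C; then 2, Bu4NI (cat.), 0 °C to rt
Reagents that add atoms: none
Why: Williamson ether synthesis, in which the alkoxide of 3 displaces the primary allylic chloride by SN2 faster than it adds reversibly to the hindered enone.

Step 3
Reactants: 4 (5S)-5-{3-[(4-methoxybenzyl)oxy]prop-1-en-2-yl}-2-methylcyclohex-2-en-1-one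
Product: 6 (2S,5S)-5-{3-[(4-methoxybenzyl)oxy]prop-1-en-2-yl}-2-methylcyclohexan-1-one, via lithium enolate 5 (not isolated)
Conditions: LiBH(s-Bu)3, THF, −78 °C; aq NH4Cl; then NaOMe (cat.), MeOH, rt
Reagents that add atoms: none
Why: the bulky trialkylborohydride should deliver hydride in a 1,4-sense (conjugate reduction of the enone), and protonation followed by base equilibration of the methyl-bearing centre should give mainly the trans-2,5-disubstituted cyclohexanone with both groups equatorial.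

Step 4
Reactants: 6 (2S,5S)-5-{3-[(4-methoxybenzyl)oxy]prop-1-en-2-yl}-2-methylcyclohexan-1-one
Product: 8 (2R,3R,6S)-2-hydroxy-3-{3-[(4-methoxybenzyl)oxy]prop-1-en-2-yl}-6-methylcyclohexan-1-one, via potassium enolate 7 (not isolated)
Conditions: KN(SiMe3)2, THF, −78 °C; then 2-(phenylsulfonyl)-3-phenyloxaziridine, −78 °C; aq NH4Cl
Reagents that add atoms: 2-(phenylsulfonyl)-3-phenyloxaziridine, O=S(=O)(N1OC1c1ccccc1)c1ccccc1
Why: the hindered amide base should deprotonate kinetically at the CH2 flank of the ketone and not at the methyl-bearing methine, and the enolate is hydroxylated by the N-sulfonyloxaziridine (enolate oxidation) anti to the neighbouring side chain.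

Step 5
Reactants: 8 (2R,3R,6S)-2-hydroxy-3-{3-[(4-methoxybenzyl)oxy]prop-1-en-2-yl}-6-methylcyclohexan-1-one
Product: 9 (1R,3S,6R)-2,2-dimethoxy-6-{3-[(4-methoxybenzyl)oxy]prop-1-en-2-yl}-3-methylcyclohexan-1-ol
Conditions: HC(OMe)3, MeOH, camphorsulfonic acid (cat.), rt
Reagents that add atoms: methanol, CO; trimethyl orthoformate, COC(OC)OC
Why: acid-catalysed ketalisation with orthoformate as water scavenger converts the only carbonyl group into its dimethyl ketal at room temperature, where the adjacent methyl-bearing centre should not epimerise and the benzylic ether survives.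

Step 6
Reactants: 9 (1R,3S,6R)-2,2-dimethoxy-6-{3-[(4-methoxybenzyl)oxy]prop-1-en-2-yl}-3-methylcyclohexan-1-ol
Product: 10 (1R,3S,6R)-2,2-dimethoxy-6-{(E)-1-[(4-methoxybenzyl)oxy]prop-1-en-2-yl}-3-methylcyclohexan-1-ol
Conditions: KOt-Bu (2.5 equiv), DMSO, rt to 50 °C; H2O
Reagents that add atoms: none
Why: base-mediated isomerisation of an allyl ether to a propenyl ether runs through a potassium-bridged cisoid oxyallyl anion, so the oxygen should end up cis to the new methyl group and trans to the ring carbon, which is the (E)-enol ether, while the hydroxyl is carried as its alkoxide.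

Step 7
Reactants: 10 (1R,3S,6R)-2,2-dimethoxy-6-{(E)-1-[(4-methoxybenzyl)oxy]prop-1-en-2-yl}-3-methylcyclohexan-1-ol
Product: 11 (3S,6R)-2,2-dimethoxy-6-{(E)-1-[(4-methoxybenzyl)oxy]prop-1-en-2-yl}-3-methylcyclohexan-1-one
Conditions: Dess–Martin periodinane, pyridine, CH2Cl2, 0 °C to rt
Reagents that add atoms: none
Why: Dess–Martin oxidation under pyridine buffering should oxidise the hindered secondary alcohol without harming the acid-sensitive enol ether or the ketal, and the alpha centre keeps its equatorial side chain, which is also the thermodynamic arrangement.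

Step 8
Reactants: 3 4-methoxybenzyl alcohol; 12 trichloroethylene
Product: 13 (E)-1,2-dichloroethenyl 4-methoxybenzyl ether
Conditions: KH, THF, 0 °C; then 12, −50 °C to rt
Reagents that add atoms: none
Why: base converts trichloroethylene into dichloroacetylene, to which the alkoxide of 3 adds in an anti sense (addition–elimination route to 1,2-dichlorovinyl ethers), giving the precursor of an alkoxyacetylide.

Step 9
Reactants: 11 (3S,6R)-2,2-dimethoxy-6-{(E)-1-[(4-methoxybenzyl)oxy]prop-1-en-2-yl}-3-methylcyclohexan-1-one; 13 (E)-1,2-dichloroethenyl 4-methoxybenzyl ether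
Product: 15 (1S,3S,6R)-2,2-dimethoxy-1-{[(4-methoxybenzyl)oxy]ethynyl}-6-{(E)-1-[(4-methoxybenzyl)oxy]prop-1-en-2-yl}-3-methylcyclohexan-1-ol, via lithium alkoxyacetylide 14 (not isolated)
Conditions: 13, n-BuLi (2.2 equiv), THF, −78 to −40 °C; then 11, −78 °C; H2O
Reagents that add atoms: none
Why: two equivalents of n-BuLi turn 13 into the lithium alkoxyacetylide (elimination, then chlorine–lithium exchange), which should add 1,2 to the ketone from the axial direction, as slim acetylides do and anti to the axial methoxy group on the neighbouring ketal carbon, so that the alkynyl group is cis to the side chain and the hydroxyl equatorial.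

Step 10
Reactants: 15 (1S,3S,6R)-2,2-dimethoxy-1-{[(4-methoxybenzyl)oxy]ethynyl}-6-{(E)-1-[(4-methoxybenzyl)oxy]prop-1-en-2-yl}-3-methylcyclohexan-1-ol
Product: 16 (1S,3S,6R)-2,2-dimethoxy-1-{(E)-2-[(4-methoxybenzyl)oxy]ethenyl}-6-{(E)-1-[(4-methoxybenzyl)oxy]prop-1-en-2-yl}-3-methylcyclohexan-1-ol
Conditions: LiAlH4, THF, 0 °C to rt; aq potassium sodium tartrate
Reagents that add atoms: none
Why: alkoxide-directed trans-hydroalumination of the propargylic alcohol followed by protonolysis should give the (E)-2-alkoxyvinyl carbinol, the usual outcome of LiAlH4 reduction of 3-hydroxy-1-alkoxyalkynes.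

Step 11
Reactants: 16 (1S,3S,6R)-2,2-dimethoxy-1-{(E)-2-[(4-methoxybenzyl)oxy]ethenyl}-6-{(E)-1-[(4-methoxybenzyl)oxy]prop-1-en-2-yl}-3-methylcyclohexan-1-ol
Product: 19 tert-butyl 2-{(1R,2R,3R,4Z,8S)-9,9-dimethoxy-2,3-bis[(4-methoxybenzyl)oxy]-4,8-dimethyl-10-oxocyclodec-4-en-1-yl}acetate, via potassium alkoxide 17 (not isolated), via potassium enolate 18 (not isolated)
Conditions: KN(SiMe3)2, 18-crown-6, THF, −78 to 0 °C; then BrCH2CO2t-Bu, −78 °C
Reagents that add atoms: tert-butyl bromoacetate, BrCC(=O)OC(C)(C)C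
Why: The potassium alkoxide 17 should undergo a charge-accelerated [3,3]-sigmatropic shift (anionic oxy-Cope rearrangement) across the hexa-1,5-diene C6=C7–C8–C3–C4=C5, in which the C3–C8 bond of the cyclohexane breaks as the C5–C6 bond forms between the two enol-ether ends; the closest known reaction type is the ring enlargement of 1,2-dialkenylcyclohexanols to cyclodec-5-enones. The ten-membered ring thus arises by a four-atom expansion of the six-membered ring through a six-centre chair transition state, not by end-to-end cyclisation. In the reacting cyclohexane chair the alkoxide, the C3 side chain and the C10 methyl are equatorial and only the C8 alkenyl group is axial, which leaves one chair transition state with both (E)-enol-ether oxygens equatorial; C5 and C6 therefore form as the threo pair in the absolute sense dictated by C3 of carvone, and the axial C2 gives the (Z)-C3=C4 alkene. Enolate 18 is then C-alkylated by the bromoacetate on its outer face, the face turned away from the former C3–C5 allyl unit and the ring interior, which places the C7 side chain syn to the C6 oxygen as the trans lactone requires. The step needs chair over boat geometry, rearrangement and alkylation faster than beta-elimination of the C6 alkoxide from the enolate, and C- over O-alkylation; these should be secured by the methyl group on C4 (which disfavours a boat), by the poor leaving group at low temperature, and by the soft reactive alkyl bromide.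

Step 12
Reactants: 19 tert-butyl 2-{(1R,2R,3R,4Z,8S)-9,9-dimethoxy-2,3-bis[(4-methoxybenzyl)oxy]-4,8-dimethyl-10-oxocyclodec-4-en-1-yl}acetate
Product: 20 tert-butyl 2-{(1S,2R,3R,4Z,8S,10S)-10-hydroxy-9,9-dimethoxy-2,3-bis[(4-methoxybenzyl)oxy]-4,8-dimethylcyclodec-4-en-1-yl}acetate
Conditions: Zn(BH4)2, Et2O, −30 to 0 °C
Reagents that add atoms: none
Why: zinc chelation between the ketone and the C6 ether oxygen should direct hydride to the face that gives the 1,3-syn C6/C8 relationship (chelation-controlled reduction of a beta-alkoxy ketone), so the all-syn C6/C7/C8 triad is expected while the tert-butyl ester stays intact.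

Step 13
Reactants: 20 tert-butyl 2-{(1S,2R,3R,4Z,8S,10S)-10-hydroxy-9,9-dimethoxy-2,3-bis[(4-methoxybenzyl)oxy]-4,8-dimethylcyclodec-4-en-1-yl}acetate
Product: 21 tert-butyl 2-{(1R,2R,3R,4Z,8S,10S)-9,9-dimethoxy-2,3-bis[(4-methoxybenzyl)oxy]-4,8-dimethyl-10-[(triethylsilyl)oxy]cyclodec-4-en-1-yl}acetate
Conditions: Et3SiCl, imidazole, DMAP (cat.), DMF, rt
Reagents that add atoms: chlorotriethylsilane, CC[Si](Cl)(CC)CC
Why: silylation with the small triethylsilyl group protects the hindered C8 hydroxyl, so that later only the C6 oxygen can lactonise and only the C5 hydroxyl can be acylated.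

Step 14
Reactants: 21 tert-butyl 2-{(1R,2R,3R,4Z,8S,10S)-9,9-dimethoxy-2,3-bis[(4-methoxybenzyl)oxy]-4,8-dimethyl-10-[(triethylsilyl)oxy]cyclodec-4-en-1-yl}acetate
Product: 22 tert-butyl 2-{(1R,2R,3R,4Z,8S,10S)-2,3-dihydroxy-9,9-dimethoxy-4,8-dimethyl-10-[(triethylsilyl)oxy]cyclodec-4-en-1-yl}acetate
Conditions: DDQ (2.5 equiv), CH2Cl2/aq NaH2PO4–Na2HPO4 buffer (pH 7), 0 °C
Reagents that add atoms: none
Why: DDQ oxidises both electron-rich benzylic ethers to oxocarbenium ions that water hydrolyses (oxidative cleavage of 4-methoxybenzyl ethers), freeing the C5 and C6 hydroxyls without touching the silyl ether, the ketal, the ester or the alkene.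

Step 15
Reactants: 22 tert-butyl 2-{(1R,2R,3R,4Z,8S,10S)-2,3-dihydroxy-9,9-dimethoxy-4,8-dimethyl-10-[(triethylsilyl)oxy]cyclodec-4-en-1-yl}acetate
Product: 23 tert-butyl 2-{(1R,2R,3S,4S,5R,8S,10S)-4,5-epoxy-2,3-dihydroxy-9,9-dimethoxy-4,8-dimethyl-10-[(triethylsilyl)oxy]cyclodecyl}acetate
Conditions: VO(acac)2 (5 mol %), t-BuOOH, CH2Cl2, 0 °C to rt
Reagents that add atoms: tert-butyl hydroperoxide, CC(C)(C)OO
Why: vanadium-catalysed hydroxyl-directed epoxidation delivers oxygen to the (Z)-trisubstituted alkene from the side of the allylic C5 hydroxyl, which in cis-cycloalkenols of medium ring size gives the cis (erythro) epoxy alcohol and hence the C4 configuration of the target.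

Step 16
Reactants: 23 tert-butyl 2-{(1R,2R,3S,4S,5R,8S,10S)-4,5-epoxy-2,3-dihydroxy-9,9-dimethoxy-4,8-dimethyl-10-[(triethylsilyl)oxy]cyclodecyl}acetate
Product: 24 2-{(1R,2R,3S,4R,8S,10S)-2,3,4-trihydroxy-9,9-dimethoxy-4,8-dimethyl-10-[(triethylsilyl)oxy]cyclodecyl}ethan-1-ol
Conditions: LiBHEt3 (excess), THF, 0 °C to rt; H2O
Reagents that add atoms: none
Why: the strongly nucleophilic hydride should open the trisubstituted epoxide by SN2 attack at the less hindered C3, leaving the C4 tertiary alcohol with its configuration untouched, and it reduces the tert-butyl ester to the primary alcohol in the same operation.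

Step 17
Reactants: 24 2-{(1R,2R,3S,4R,8S,10S)-2,3,4-trihydroxy-9,9-dimethoxy-4,8-dimethyl-10-[(triethylsilyl)oxy]cyclodecyl}ethan-1-ol
Product: 26 (3aR,4S,6S,10R,11S,11aR)-10,11-dihydroxy-5,5-dimethoxy-6,10-dimethyl-4-[(triethylsilyl)oxy]decahydrocyclodeca[b]furan-2(3H)-one, via lactol 25 (not isolated)
Conditions: TEMPO (10 mol %), KBr (10 mol %), NaOCl (2.2 equiv), NaHCO3, CH2Cl2/H2O, 0 °C
Reagents that add atoms: none
Why: oxoammonium oxidation is selective for the primary alcohol, the aldehyde is trapped by the gamma C6 hydroxyl as the five-membered lactol and oxidised on to the gamma-lactone (oxidative lactonisation of a 1,4-diol), while the hindered secondary and tertiary hydroxyls should be left alone and no glycol cleavage is expected with this oxidant.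

Step 18
Reactants: 26 (3aR,4S,6S,10R,11S,11aR)-10,11-dihydroxy-5,5-dimethoxy-6,10-dimethyl-4-[(triethylsilyl)oxy]decahydrocyclodeca[b]furan-2(3H)-one
Product: 28 (3aR,4S,6S,10R,11S,11aR)-10,11-dihydroxy-5,5-dimethoxy-6,10-dimethyl-3-methylidene-4-[(triethylsilyl)oxy]decahydrocyclodeca[b]furan-2(3H)-one, via sodium hydroxymethylidene-lactone salt 27 (not isolated)
Conditions: NaH (excess), HCO2Et, THF, 0 °C to rt; then (CH2O)n, THF, 50 °C; aq K2CO3
Reagents that add atoms: formaldehyde (from paraformaldehyde), C=O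
Why: Claisen formylation of the lactone gives the alpha-hydroxymethylidene salt, whose aldol addition to formaldehyde is followed by formyl transfer and loss of formate (alpha-methylenation of a lactone), the two free hydroxyls being carried as alkoxides and any formate esters cleaved in the carbonate work-up.

Step 19
Reactants: 28 (3aR,4S,6S,10R,11S,11aR)-10,11-dihydroxy-5,5-dimethoxy-6,10-dimethyl-3-methylidene-4-[(triethylsilyl)oxy]decahydrocyclodeca[b]furan-2(3H)-one
Product: 29 (3aR,4S,6S,10R,11S,11aR)-10-hydroxy-5,5-dimethoxy-6,10-dimethyl-3-methylidene-2-oxo-4-[(triethylsilyl)oxy]dodecahydrocyclodeca[b]furan-11-yl 3-methylbutanoate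
Conditions: 3-methylbutanoyl chloride, pyridine, DMAP (cat.), CH2Cl2, 0 °C to rt
Reagents that add atoms: 3-methylbutanoyl chloride, CC(C)CC(=O)Cl
Why: DMAP-catalysed acylation should esterify only the secondary C5 hydroxyl, because the C4 hydroxyl is tertiary and the C8 hydroxyl is silylated.

Step 20
Reactants: 29 (3aR,4S,6S,10R,11S,11aR)-10-hydroxy-5,5-dimethoxy-6,10-dimethyl-3-methylidene-2-oxo-4-[(triethylsilyl)oxy]dodecahydrocyclodeca[b]furan-11-yl 3-methylbutanoate
Product: 30 CNP0240128.1, (3aS,4S,6S,10R,11S,11aR)-4,10-dihydroxy-6,10-dimethyl-3-methylidene-2,5-dioxododecahydrocyclodeca[b]furan-11-yl 3-methylbutanoate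
Conditions: 48% aq HF, MeCN, 0 °C to rt
Reagents that add atoms: water, O
Why: aqueous HF cleaves the triethylsilyl ether and hydrolyses the dimethyl ketal to the C9 ketone in one operation, under conditions that should spare the ester, the methylene lactone and the tertiary alcohol.

**Compound list**

1 | (S)-(+)-carvone, (5S)-2-methyl-5-(prop-1-en-2-yl)cyclohex-2-en-1-one | O=C1C(C)=CC[C@H](C(C)=C)C1 | starting material
2 | (5S)-5-(3-chloroprop-1-en-2-yl)-2-methylcyclohex-2-en-1-one | O=C1C(C)=CC[C@H](C(=C)CCl)C1 | intermediate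
3 | 4-methoxybenzyl alcohol | COc1ccc(CO)cc1 | starting material
4 | (5S)-5-{3-[(4-methoxybenzyl)oxy]prop-1-en-2-yl}-2-methylcyclohex-2-en-1-one | O=C1C(C)=CC[C@H](C(=C)COCc2ccc(OC)cc2)C1 | intermediate
5 | lithium (5S)-5-{3-[(4-methoxybenzyl)oxy]prop-1-en-2-yl}-2-methylcyclohex-1-en-1-olate | [Li]OC1=C(C)CC[C@H](C(=C)COCc2ccc(OC)cc2)C1 | intermediate
6 | (2S,5S)-5-{3-[(4-methoxybenzyl)oxy]prop-1-en-2-yl}-2-methylcyclohexan-1-one | O=C1[C@@H](C)CC[C@H](C(=C)COCc2ccc(OC)cc2)C1 | intermediate
7 | potassium (3S,6S)-3-{3-[(4-methoxybenzyl)oxy]prop-1-en-2-yl}-6-methylcyclohex-1-en-1-olate | [K]OC=1[C@@H](C)CC[C@H](C(=C)COCc2ccc(OC)cc2)C=1 | intermediate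
8 | (2R,3R,6S)-2-hydroxy-3-{3-[(4-methoxybenzyl)oxy]prop-1-en-2-yl}-6-methylcyclohexan-1-one | O=C1[C@@H](C)CC[C@H](C(=C)COCc2ccc(OC)cc2)[C@H]1O | intermediate
9 | (1R,3S,6R)-2,2-dimethoxy-6-{3-[(4-methoxybenzyl)oxy]prop-1-en-2-yl}-3-methylcyclohexan-1-ol | COC1(OC)[C@@H](C)CC[C@H](C(=C)COCc2ccc(OC)cc2)[C@H]1O | intermediate
10 | (1R,3S,6R)-2,2-dimethoxy-6-{(E)-1-[(4-methoxybenzyl)oxy]prop-1-en-2-yl}-3-methylcyclohexan-1-ol | COC1(OC)[C@@H](C)CC[C@H](/C(C)=C/OCc2ccc(OC)cc2)[C@H]1O | intermediate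
11 | (3S,6R)-2,2-dimethoxy-6-{(E)-1-[(4-methoxybenzyl)oxy]prop-1-en-2-yl}-3-methylcyclohexan-1-one | COC1(OC)[C@@H](C)CC[C@H](/C(C)=C/OCc2ccc(OC)cc2)C1=O | intermediate
12 | trichloroethylene | ClC=C(Cl)Cl | starting material
13 | (E)-1,2-dichloroethenyl 4-methoxybenzyl ether | COc1ccc(CO/C(Cl)=C\Cl)cc1 | intermediate
14 | lithium [(4-methoxybenzyl)oxy]acetylide | [Li]C#COCc1ccc(OC)cc1 | intermediate
15 | (1S,3S,6R)-2,2-dimethoxy-1-{[(4-methoxybenzyl)oxy]ethynyl}-6-{(E)-1-[(4-methoxybenzyl)oxy]prop-1-en-2-yl}-3-methylcyclohexan-1-ol | COC1(OC)[C@@H](C)CC[C@H](/C(C)=C/OCc2ccc(OC)cc2)[C@]1(O)C#COCc3ccc(OC)cc3 | intermediate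
16 | (1S,3S,6R)-2,2-dimethoxy-1-{(E)-2-[(4-methoxybenzyl)oxy]ethenyl}-6-{(E)-1-[(4-methoxybenzyl)oxy]prop-1-en-2-yl}-3-methylcyclohexan-1-ol | COC1(OC)[C@@H](C)CC[C@H](/C(C)=C/OCc2ccc(OC)cc2)[C@]1(O)/C=C/OCc3ccc(OC)cc3 | intermediate
17 | potassium alkoxide of 16 | COC1(OC)[C@@H](C)CC[C@H](/C(C)=C/OCc2ccc(OC)cc2)[C@]1(O[K])/C=C/OCc3ccc(OC)cc3 | intermediate
18 | potassium (1Z,3R,4R,5Z,9S)-10,10-dimethoxy-3,4-bis[(4-methoxybenzyl)oxy]-5,9-dimethylcyclodeca-1,5-dien-1-olate | [K]O/C1=C\[C@@H](OCc2ccc(OC)cc2)[C@H](OCc3ccc(OC)cc3)/C(C)=C\CC[C@H](C)C1(OC)OC | intermediate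
19 | tert-butyl 2-{(1R,2R,3R,4Z,8S)-9,9-dimethoxy-2,3-bis[(4-methoxybenzyl)oxy]-4,8-dimethyl-10-oxocyclodec-4-en-1-yl}acetate | O=C1[C@H](CC(=O)OC(C)(C)C)[C@@H](OCc2ccc(OC)cc2)[C@H](OCc3ccc(OC)cc3)/C(C)=C\CC[C@H](C)C1(OC)OC | intermediate
20 | tert-butyl 2-{(1S,2R,3R,4Z,8S,10S)-10-hydroxy-9,9-dimethoxy-2,3-bis[(4-methoxybenzyl)oxy]-4,8-dimethylcyclodec-4-en-1-yl}acetate | O[C@H]1[C@H](CC(=O)OC(C)(C)C)[C@@H](OCc2ccc(OC)cc2)[C@H](OCc3ccc(OC)cc3)/C(C)=C\CC[C@H](C)C1(OC)OC | intermediate
21 | tert-butyl 2-{(1R,2R,3R,4Z,8S,10S)-9,9-dimethoxy-2,3-bis[(4-methoxybenzyl)oxy]-4,8-dimethyl-10-[(triethylsilyl)oxy]cyclodec-4-en-1-yl}acetate | CC[Si](CC)(CC)O[C@H]1[C@H](CC(=O)OC(C)(C)C)[C@@H](OCc2ccc(OC)cc2)[C@H](OCc3ccc(OC)cc3)/C(C)=C\CC[C@H](C)C1(OC)OC | intermediate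
22 | tert-butyl 2-{(1R,2R,3R,4Z,8S,10S)-2,3-dihydroxy-9,9-dimethoxy-4,8-dimethyl-10-[(triethylsilyl)oxy]cyclodec-4-en-1-yl}acetate | CC[Si](CC)(CC)O[C@H]1[C@H](CC(=O)OC(C)(C)C)[C@@H](O)[C@H](O)/C(C)=C\CC[C@H](C)C1(OC)OC | intermediate
23 | tert-butyl 2-{(1R,2R,3S,4S,5R,8S,10S)-4,5-epoxy-2,3-dihydroxy-9,9-dimethoxy-4,8-dimethyl-10-[(triethylsilyl)oxy]cyclodecyl}acetate | CC[Si](CC)(CC)O[C@H]1[C@H](CC(=O)OC(C)(C)C)[C@@H](O)[C@H](O)[C@]2(C)O[C@@H]2CC[C@H](C)C1(OC)OC | intermediate
24 | 2-{(1R,2R,3S,4R,8S,10S)-2,3,4-trihydroxy-9,9-dimethoxy-4,8-dimethyl-10-[(triethylsilyl)oxy]cyclodecyl}ethan-1-ol | CC[Si](CC)(CC)O[C@H]1[C@H](CCO)[C@@H](O)[C@H](O)[C@](C)(O)CCC[C@H](C)C1(OC)OC | intermediate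
25 | lactol of 24 (2-hydroxy analogue of 26; both configurations at the lactol carbon) | CC[Si](CC)(CC)O[C@H]1[C@@H]2CC(O)O[C@H]2[C@H](O)[C@](C)(O)CCC[C@H](C)C1(OC)OC | intermediate
26 | (3aR,4S,6S,10R,11S,11aR)-10,11-dihydroxy-5,5-dimethoxy-6,10-dimethyl-4-[(triethylsilyl)oxy]decahydrocyclodeca[b]furan-2(3H)-one | CC[Si](CC)(CC)O[C@H]1[C@@H]2CC(=O)O[C@H]2[C@H](O)[C@](C)(O)CCC[C@H](C)C1(OC)OC | intermediate
27 | sodium salt of the 3-(hydroxymethylidene) derivative of 26 (hydroxyls drawn free) | CC[Si](CC)(CC)O[C@H]1[C@@H]2C(=CO[Na])C(=O)O[C@H]2[C@H](O)[C@](C)(O)CCC[C@H](C)C1(OC)OC | intermediate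
28 | (3aR,4S,6S,10R,11S,11aR)-10,11-dihydroxy-5,5-dimethoxy-6,10-dimethyl-3-methylidene-4-[(triethylsilyl)oxy]decahydrocyclodeca[b]furan-2(3H)-one | CC[Si](CC)(CC)O[C@H]1[C@@H]2C(=C)C(=O)O[C@H]2[C@H](O)[C@](C)(O)CCC[C@H](C)C1(OC)OC | intermediate
29 | (3aR,4S,6S,10R,11S,11aR)-10-hydroxy-5,5-dimethoxy-6,10-dimethyl-3-methylidene-2-oxo-4-[(triethylsilyl)oxy]dodecahydrocyclodeca[b]furan-11-yl 3-methylbutanoate | CC[Si](CC)(CC)O[C@H]1[C@@H]2C(=C)C(=O)O[C@H]2[C@H](OC(=O)CC(C)C)[C@](C)(O)CCC[C@H](C)C1(OC)OC | intermediate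
30 | CNP0240128.1, (3aS,4S,6S,10R,11S,11aR)-4,10-dihydroxy-6,10-dimethyl-3-methylidene-2,5-dioxododecahydrocyclodeca[b]furan-11-yl 3-methylbutanoate | C=C1C(=O)O[C@@H]2[C@@H]1[C@H](O)C(=O)[C@@H](C)CCC[C@@](C)(O)[C@H]2OC(=O)CC(C)C | target

**Step count and risks**

Total: 20 steps. Longest linear sequence: 19 steps (steps 1–7 and 9–20, from (S)-carvone); step 8 is a one-step branch.

Most likely to fail:

1. Step 11. The potassium enolate may lose the C6 alkoxide by beta-elimination or be O-alkylated before C-alkylation, or the alkoxide may fragment instead of rearranging. Fallback: separate the pericyclic step from the enolate chemistry. Compound 16 is silylated (Me3SiCl, imidazole) to its trimethylsilyl ether F1, which is heated (decalin, about 200 °C) in a neutral siloxy-Cope rearrangement through the same chair to the ring-expanded trimethylsilyl enol ether F2. MeLi at −78 °C then releases the lithium enolate F3 regiospecifically, and tert-butyl bromoacetate alkylates it to rejoin the route at 19.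

2. Step 12. Hydride addition to the ring ketone may show poor facial selectivity if the ring conformation overrides chelate control. Fallback: internal hydride delivery. From 19 both benzylic ethers are removed first (DDQ, buffered) to give the keto diol F4, and the free C6 hydroxyl directs a Narasaka–Prasad reduction (Et2BOMe, NaBH4, −78 °C) to the 1,3-syn triol F5. The vicinal C5/C6 diol is tied up as the cyclic carbonate F6 (carbonyldiimidazole), the C8 hydroxyl is silylated (Et3SiOTf, 2,6-lutidine) to the silyl ether carbonate F7, and methanolysis of the carbonate (K2CO3, MeOH) returns to the route at 22.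

3. Step 15. Oxygen may be delivered to the wrong alkene face, or the epoxide may open transannularly. Fallback: radical Markovnikov hydration in place of epoxidation and hydride opening. From 22 the alkene is hydrated directly (Mn(dpm)3, PhSiH3, O2, Mukaiyama hydration) to the tertiary alcohol F8, and LiBHEt3 reduction of its tert-butyl ester returns to the route at 24, passing over 23.

**Further compounds**

F1 | step 11 | trimethylsilyl ether of 16 | COC1(OC)[C@@H](C)CC[C@H](/C(C)=C/OCc2ccc(OC)cc2)[C@]1(O[Si](C)(C)C)/C=C/OCc3ccc(OC)cc3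
F2 | step 11 | (1Z,3R,4R,5Z,9S)-10,10-dimethoxy-3,4-bis[(4-methoxybenzyl)oxy]-5,9-dimethyl-1-[(trimethylsilyl)oxy]cyclodeca-1,5-diene | C[Si](C)(C)O/C1=C\[C@@H](OCc2ccc(OC)cc2)[C@H](OCc3ccc(OC)cc3)/C(C)=C\CC[C@H](C)C1(OC)OC
F3 | step 11 | lithium enolate corresponding to 18 | [Li]O/C1=C\[C@@H](OCc2ccc(OC)cc2)[C@H](OCc3ccc(OC)cc3)/C(C)=C\CC[C@H](C)C1(OC)OC
F4 | step 12 | keto diol, 19 without its two 4-methoxybenzyl groups | O=C1[C@H](CC(=O)OC(C)(C)C)[C@@H](O)[C@H](O)/C(C)=C\CC[C@H](C)C1(OC)OC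
F5 | step 12 | 1,3-syn triol, tert-butyl 2-[2,3,10-trihydroxy-9,9-dimethoxy-4,8-dimethylcyclodec-4-en-1-yl]acetate | O[C@H]1[C@H](CC(=O)OC(C)(C)C)[C@@H](O)[C@H](O)/C(C)=C\CC[C@H](C)C1(OC)OC
F6 | step 12 | C5/C6 cyclic carbonate of F5 | O[C@H]1[C@H](CC(=O)OC(C)(C)C)[C@H]2OC(=O)O[C@@H]2/C(C)=C\CC[C@H](C)C1(OC)OC
F7 | step 12 | C8 triethylsilyl ether of F6 | CC[Si](CC)(CC)O[C@H]1[C@H](CC(=O)OC(C)(C)C)[C@H]2OC(=O)O[C@@H]2/C(C)=C\CC[C@H](C)C1(OC)OC
F8 | step 15 | tert-butyl 2-{2,3,4-trihydroxy-9,9-dimethoxy-4,8-dimethyl-10-[(triethylsilyl)oxy]cyclodecyl}acetate (tert-butyl ester corresponding to 24) | CC[Si](CC)(CC)O[C@H]1[C@H](CC(=O)OC(C)(C)C)[C@@H](O)[C@H](O)[C@](C)(O)CCC[C@H](C)C1(OC)OC
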